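**Assumption:** the target is a planar, achiral flavone with no stereocentre, so no enantiocontrol is needed. The C2 centre in the transient intermediates 4 and 6–8 is racemic and is erased on aromatisation.

## Retrosynthetic overview
1. Target 10 comes from 9 by global O-debenzylation, which unmasks the air-sensitive pyrogallol of ring B last.
2. 9 comes from chalcone 5 in one operation. It closes O1–C2 (ring C), then builds C3–N and converts it to C3–OMe, with methanol as the source of the 3-OMe group. No phenol-selective methylation is needed.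
3. 5 comes from aldol condensation of ketone 2 with aldehyde 3.
4. 2 comes from double C-methylation of phloroacetophenone 1.
5. Rings A and B are bought as arenes. Ring C (the pyranone) is the only ring formed, in step 3.

## Route

**Step 1**
Reactants: 1 1-(2,4,6-trihydroxyphenyl)ethan-1-one (phloroacetophenone)
Product: 2 1-(2,4,6-trihydroxy-3,5-dimethylphenyl)ethan-1-one
Conditions: NaOMe (2.2 equiv), MeI (2.1 equiv), MeOH, 0 → 45 °C, 6 h; 1 M HCl work-up; chromatography or crystallisation
Reagents that add atoms: iodomethane, CI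
Why: The ambident acylphloroglucinolate anion alkylates at carbon in protic medium (C-alkylation of a vinylogous-acid enolate), each of the two free ring positions takes one methyl group, and limiting MeI holds back gem-dimethylation (about 40–50 % expected).

**Step 2**
Reactants: 2 1-(2,4,6-trihydroxy-3,5-dimethylphenyl)ethan-1-one; 3 3,4,5-tris(benzyloxy)benzaldehyde
Product: 5 (E)-1-(2,4,6-trihydroxy-3,5-dimethylphenyl)-3-[3,4,5-tris(benzyloxy)phenyl]prop-2-en-1-one, via aldol adduct 4 (not isolated)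
Conditions: LiN(SiMe3)2 (4.2 equiv), THF, −78 → −10 °C, 1.5 h; 3 (1.1 equiv), −78 °C → rt, 16 h; 1 M HCl
Reagents that add atoms: none
Why: This is a protecting-group-free Claisen–Schmidt condensation through the tetralithiated ketone (three phenoxides plus the enolate), whose carbon is the only reactive nucleophile, and E1cB loss of water from 4 gives the thermodynamic E-enone.

**Step 3**
Reactants: 5 (E)-1-(2,4,6-trihydroxy-3,5-dimethylphenyl)-3-[3,4,5-tris(benzyloxy)phenyl]prop-2-en-1-one
Product: 9 5,7-dihydroxy-3-methoxy-6,8-dimethyl-2-[3,4,5-tris(benzyloxy)phenyl]-4H-chromen-4-one, via flavanone 6 (not isolated), via 3-oximinoflavanone 7 (not isolated), via 3,3-dimethoxyflavanone 8 (not isolated)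
Conditions: HCl (1.25 M in MeOH, 3 equiv), MeOH–CH2Cl2 3:1, 45 °C, 3 h; then HC(OMe)3 (5 equiv), t-BuONO (3 equiv, portionwise), 0 → 50 °C, pressure tube, Ar
Reagents that add atoms: methanol, CO; tert-butyl nitrite, CC(C)(C)ON=O (its N and O stay only in intermediate 7)
Why: Proposed new method: acid closes ring C by 6-endo oxa-Michael addition of an ortho OH (ring A is symmetric, so either OH gives the same 6), the enol of 6 is C-nitrosated at C3 (C–N bond) and tautomerises to oxime 7, a second nitrite N-nitrosates 7 so that methanol adds to C3 and N2O leaves to give ketal 8 (C–O bonds), and 8 loses methanol and H-2 under the same acid to aromatise to pyranone 9, with HC(OMe)3 removing the one equivalent of water that would otherwise lead to the flavonol; oxygen arrives as a nucleophile at the only electrophilic carbon under non-alkylating acidic conditions, so the free 5-OH and 7-OH cannot be methylated, and the C6/C8 methyl groups block ring C-nitrosation; the closest known reaction types are the Kostanecki nitrosation of flavanones to 3-oximinoflavanones (hydrolysed to flavonols) and the nitrosative acetalisation of methyl ketones to alpha-keto acetals by alkyl nitrite/HCl/alcohol, and to my knowledge neither has been applied to turn a chalcone or flavanone directly into a 3-alkoxyflavone.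

**Step 4**
Reactants: 9 5,7-dihydroxy-3-methoxy-6,8-dimethyl-2-[3,4,5-tris(benzyloxy)phenyl]-4H-chromen-4-one
Product: 10 5,7-dihydroxy-3-methoxy-6,8-dimethyl-2-(3,4,5-trihydroxyphenyl)-4H-chromen-4-one (6,8-di-C-methylmyricetin 3-methyl ether)
Conditions: H2 (1 atm), 10 % Pd/C, THF–MeOH 1:1, rt, 5 h; filtration under Ar
Reagents that add atoms: none
Why: This is catalytic hydrogenolysis of three aryl benzyl ethers, and the tetrasubstituted vinylogous-ester C2=C3 bond, the 3-OMe group and the chelated ketone are inert at 1 atm.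

## Compound list
1 | 1-(2,4,6-trihydroxyphenyl)ethan-1-one | CC(=O)c1c(O)cc(O)cc1O | starting material
2 | 1-(2,4,6-trihydroxy-3,5-dimethylphenyl)ethan-1-one | CC(=O)c1c(O)c(C)c(O)c(C)c1O | intermediate
3 | 3,4,5-tris(benzyloxy)benzaldehyde | O=Cc1cc(OCc2ccccc2)c(OCc2ccccc2)c(OCc2ccccc2)c1 | starting material
4 | rac-3-hydroxy-1-(2,4,6-trihydroxy-3,5-dimethylphenyl)-3-[3,4,5-tris(benzyloxy)phenyl]propan-1-one (aldol adduct, lithium salt in the flask) | OC(CC(=O)c1c(O)c(C)c(O)c(C)c1O)c1cc(OCc2ccccc2)c(OCc2ccccc2)c(OCc2ccccc2)c1 | intermediate (not isolated)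
5 | (E)-1-(2,4,6-trihydroxy-3,5-dimethylphenyl)-3-[3,4,5-tris(benzyloxy)phenyl]prop-2-en-1-one | O=C(/C=C/c1cc(OCc2ccccc2)c(OCc2ccccc2)c(OCc2ccccc2)c1)c1c(O)c(C)c(O)c(C)c1O | intermediate
6 | rac-5,7-dihydroxy-6,8-dimethyl-2-[3,4,5-tris(benzyloxy)phenyl]chroman-4-one | O=C1CC(c2cc(OCc3ccccc3)c(OCc3ccccc3)c(OCc3ccccc3)c2)Oc2c(C)c(O)c(C)c(O)c21 | intermediate (not isolated)
7 | rac-5,7-dihydroxy-3-(hydroxyimino)-6,8-dimethyl-2-[3,4,5-tris(benzyloxy)phenyl]chroman-4-one (C=N geometry not fixed) | O=C1C(=NO)C(c2cc(OCc3ccccc3)c(OCc3ccccc3)c(OCc3ccccc3)c2)Oc2c(C)c(O)c(C)c(O)c21 | intermediate (not isolated)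
8 | rac-5,7-dihydroxy-3,3-dimethoxy-6,8-dimethyl-2-[3,4,5-tris(benzyloxy)phenyl]chroman-4-one | COC1(OC)C(c2cc(OCc3ccccc3)c(OCc3ccccc3)c(OCc3ccccc3)c2)Oc2c(C)c(O)c(C)c(O)c2C1=O | intermediate (not isolated)
9 | 5,7-dihydroxy-3-methoxy-6,8-dimethyl-2-[3,4,5-tris(benzyloxy)phenyl]-4H-chromen-4-one | COc1c(-c2cc(OCc3ccccc3)c(OCc3ccccc3)c(OCc3ccccc3)c2)oc2c(C)c(O)c(C)c(O)c2c1=O | intermediate
10 | 6,8-di-C-methylmyricetin 3-methyl ether | COc1c(-c2cc(O)c(O)c(O)c2)oc2c(C)c(O)c(C)c(O)c2c1=O | target

## Step count and risks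
Total step count: 4. Longest linear sequence: 4 (1 → 2 → 5 → 9 → 10).

**Step 1 (control of mono-, di- and tri-methylation).**
- The risk is a mixture with the mono-methyl and the dearomatised gem-dimethyl products.
- The fallback sets out from 1 and comes back at 2. It replaces SN2 alkylation by aminomethylation and hydrogenolysis.
- Treating 1 with aqueous CH2O and morpholine (2.2 equiv each, EtOH, rt) gives the bis-Mannich base 1-[2,4,6-trihydroxy-3,5-bis(morpholin-4-ylmethyl)phenyl]ethan-1-one F1. The reversible Mannich step cannot build a quaternary ring carbon, so substitution stops at two.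
- Hydrogenolysis of both benzylic C–N bonds (H2 4 bar, Pd/C, MeOH–AcOH, 50 °C) then gives 2.

**Step 2 (polyanion aldol).**
- The risks are poor solubility or reactivity of the tetra-anion, and loss of the aldehyde to the amide base.
- The fallback sets out from 2 and comes back at 5. It uses a protected ketone and a classical hydroxide-mediated condensation.
- MOMCl (2.3 equiv) and i-Pr2NEt in CH2Cl2 at 0 °C leave only the chelated OH free, giving 1-[2-hydroxy-4,6-bis(methoxymethoxy)-3,5-dimethylphenyl]ethan-1-one F2.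
- Condensation of this ketone with 3 (KOH, EtOH, rt) gives (E)-1-[2-hydroxy-4,6-bis(methoxymethoxy)-3,5-dimethylphenyl]-3-[3,4,5-tris(benzyloxy)phenyl]prop-2-en-1-one F3.
- The HCl/MeOH stage that opens step 3 strips both MOM groups and delivers 5, which is already equilibrating to 6.

**Step 3 (proposed new step, the most uncertain).**
- The failure modes are:
  - Beckmann-type fragmentation of the alpha-keto oxime 7;
  - capture of water, giving the flavonol;
  - oxidation or ipso-attack on the free ring A phenols;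
  - nitrosation of ring B.
- The fallback uses known chemistry, sets out from 5 and comes back at 10.
- I2 (cat.) in DMSO at 120 °C cyclises and dehydrogenates 5 to the flavone 5,7-dihydroxy-6,8-dimethyl-2-[3,4,5-tris(benzyloxy)phenyl]-4H-chromen-4-one F4.
- BnBr, K2CO3 and KI in DMF at 80 °C give 5,7-bis(benzyloxy)-6,8-dimethyl-2-[3,4,5-tris(benzyloxy)phenyl]-4H-chromen-4-one F5.
- Dimethyldioxirane (acetone–CH2Cl2, 0 °C) gives the racemic flavone 2,3-epoxide F6.
- Catalytic TsOH opens this epoxide to 5,7-bis(benzyloxy)-3-hydroxy-6,8-dimethyl-2-[3,4,5-tris(benzyloxy)phenyl]-4H-chromen-4-one F7.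
- MeI and K2CO3 in acetone methylate the only free OH, giving 5,7-bis(benzyloxy)-3-methoxy-6,8-dimethyl-2-[3,4,5-tris(benzyloxy)phenyl]-4H-chromen-4-one F8.
- Hydrogenolysis under the step 4 conditions removes all five benzyl groups and gives 10.

## Further compounds
F1 | step 1 | 1-[2,4,6-trihydroxy-3,5-bis(morpholin-4-ylmethyl)phenyl]ethan-1-one | CC(=O)c1c(O)c(CN2CCOCC2)c(O)c(CN2CCOCC2)c1O
F2 | step 2 | 1-[2-hydroxy-4,6-bis(methoxymethoxy)-3,5-dimethylphenyl]ethan-1-one | CC(=O)c1c(O)c(C)c(OCOC)c(C)c1OCOC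
F3 | step 2 | (E)-1-[2-hydroxy-4,6-bis(methoxymethoxy)-3,5-dimethylphenyl]-3-[3,4,5-tris(benzyloxy)phenyl]prop-2-en-1-one | O=C(/C=C/c1cc(OCc2ccccc2)c(OCc2ccccc2)c(OCc2ccccc2)c1)c1c(O)c(C)c(OCOC)c(C)c1OCOC
F4 | step 3 | 5,7-dihydroxy-6,8-dimethyl-2-[3,4,5-tris(benzyloxy)phenyl]-4H-chromen-4-one | O=c1cc(-c2cc(OCc3ccccc3)c(OCc3ccccc3)c(OCc3ccccc3)c2)oc2c(C)c(O)c(C)c(O)c12
F5 | step 3 | 5,7-bis(benzyloxy)-6,8-dimethyl-2-[3,4,5-tris(benzyloxy)phenyl]-4H-chromen-4-one | O=c1cc(-c2cc(OCc3ccccc3)c(OCc3ccccc3)c(OCc3ccccc3)c2)oc2c(C)c(OCc3ccccc3)c(C)c(OCc3ccccc3)c12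
F6 | step 3 | racemic 2,3-epoxide of F5 | O=C1C2OC2(c2cc(OCc3ccccc3)c(OCc3ccccc3)c(OCc3ccccc3)c2)Oc2c(C)c(OCc3ccccc3)c(C)c(OCc3ccccc3)c21
F7 | step 3 | 5,7-bis(benzyloxy)-3-hydroxy-6,8-dimethyl-2-[3,4,5-tris(benzyloxy)phenyl]-4H-chromen-4-one | O=c1c(O)c(-c2cc(OCc3ccccc3)c(OCc3ccccc3)c(OCc3ccccc3)c2)oc2c(C)c(OCc3ccccc3)c(C)c(OCc3ccccc3)c12
F8 | step 3 | 5,7-bis(benzyloxy)-3-methoxy-6,8-dimethyl-2-[3,4,5-tris(benzyloxy)phenyl]-4H-chromen-4-one | COc1c(-c2cc(OCc3ccccc3)c(OCc3ccccc3)c(OCc3ccccc3)c2)oc2c(C)c(OCc3ccccc3)c(C)c(OCc3ccccc3)c2c1=O
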